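**Assumption:** the target has no stereocentre and is achiral, so "single enantiomer" means the single compound drawn; 2-(benzyloxy)-5-bromophenol is taken as a catalogue compound. The route is designed from known reaction classes and has not been run.

## Retrosynthetic overview

- Target ⇐ macrocyclic stilbene benzyl ether, by one hydrogenation that saturates the A–D bridge and frees the ring-C phenol.
- Macrocyclic stilbene ⇐ open-chain dialdehyde, by intramolecular McMurry coupling (A–D bridge); this closes the 18-membered ring, the only ring formed.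
- Dialdehyde ⇐ diaryl alkyne (B–C bridge), by alkyne saturation; diaryl alkyne ⇐ Sonogashira coupling of an A–O–B alkyne with a C–O–D aryl bromide.
- Both diaryl ethers ⇐ SNAr of phenols on fluorobenzaldehydes; the formyl groups that activate SNAr later become the A–D bridge.
- All four benzene rings are bought; no protecting-group step apart from the benzyl ether carried in from the starting material.

## Route

Step 1
Reactants: 1 3-ethynylphenol; 2 2-fluoro-3-methoxybenzaldehyde
Product: 3 2-(3-ethynylphenoxy)-3-methoxybenzaldehyde
Conditions: K2CO3, DMF, 90 °C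
Reagents that add atoms: none
Why: SNAr in which the ortho-formyl group activates the C–F bond of 2 toward the phenoxide of 1, while carbonate at 90 °C leaves the terminal alkyne and the non-enolisable aldehyde intact; no stereocentre is formed.

Step 2
Reactants: 4 2-(benzyloxy)-5-bromophenol; 5 4-fluorobenzaldehyde
Product: 6 4-[2-(benzyloxy)-5-bromophenoxy]benzaldehyde
Conditions: K2CO3, DMF, 120 °C
Reagents that add atoms: none
Why: SNAr of the phenoxide of 4 on para-formyl-activated 4-fluorobenzaldehyde, with the unactivated aryl bromide and the benzyl ether inert.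

Step 3
Reactants: 3 2-(3-ethynylphenoxy)-3-methoxybenzaldehyde; 6 4-[2-(benzyloxy)-5-bromophenoxy]benzaldehyde
Product: 7 2-[3-({4-(benzyloxy)-3-(4-formylphenoxy)phenyl}ethynyl)phenoxy]-3-methoxybenzaldehyde
Conditions: PdCl2(MeCN)2 (2 mol%), XPhos (6 mol%), Cs2CO3, MeCN, 80 °C
Reagents that add atoms: none
Why: Copper-free Sonogashira coupling in which the electron-rich bulky XPhos–Pd(0) inserts into the electron-rich C–Br bond of 6, the absence of copper suppresses Glaser homocoupling of 3, and both aldehydes tolerate the carbonate base.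

Step 4
Reactants: 7 2-[3-({4-(benzyloxy)-3-(4-formylphenoxy)phenyl}ethynyl)phenoxy]-3-methoxybenzaldehyde
Product: 9 2-[3-(2-{4-(benzyloxy)-3-(4-formylphenoxy)phenyl}ethyl)phenoxy]-3-methoxybenzaldehyde, via Z-stilbene dialdehyde 8 (not isolated)
Conditions: H2 (1 atm), 10% Pd/C, Ph2S (cat.), EtOAc, rt
Reagents that add atoms: none
Why: Chemoselective catalytic hydrogenation on sulfide-poisoned Pd/C saturates the diaryl alkyne through the Z-alkene, while the poison suppresses the slower hydrogenolysis of the aryl benzyl ether and reduction of the aryl aldehydes.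

Step 5
Reactants: 9 2-[3-(2-{4-(benzyloxy)-3-(4-formylphenoxy)phenyl}ethyl)phenoxy]-3-methoxybenzaldehyde
Product: 10 macrocyclic stilbene benzyl ether (target skeleton with the A–D bridge as CH=CH and the ring-C oxygen as OBn; E/Z mixture, Z drawn)
Conditions: TiCl4, Zn, pyridine, THF, reflux, slow addition of 9 (final ca. 2 mM)
Reagents that add atoms: none
Why: Intramolecular McMurry reductive coupling of the two aryl aldehydes under high dilution closes the 18-membered ring as a stilbene; its geometry does not matter because it is saturated next, and loss of the benzyl group here would be harmless because step 6 removes it anyway.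

Step 6
Reactants: 10 macrocyclic stilbene benzyl ether
Product: 11 CNP0309263.0 (marchantin C type macrocycle with ring-A OMe and ring-C OH)
Conditions: H2 (1 atm), 10% Pd/C, EtOAc–MeOH, rt
Reagents that add atoms: none
Why: Catalytic hydrogenation saturates the stilbene and hydrogenolyses the benzyl ether in one operation, leaving the methyl ether and both diaryl ethers untouched; the product is achiral.

## Compound list

1 | 3-ethynylphenol | C#Cc1cccc(O)c1 | starting material
2 | 2-fluoro-3-methoxybenzaldehyde | COc1cccc(C=O)c1F | starting material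
3 | 2-(3-ethynylphenoxy)-3-methoxybenzaldehyde | COc1cccc(C=O)c1Oc1cccc(C#C)c1 | intermediate
4 | 2-(benzyloxy)-5-bromophenol | Oc1cc(Br)ccc1OCc1ccccc1 | starting material
5 | 4-fluorobenzaldehyde | O=Cc1ccc(F)cc1 | starting material
6 | 4-[2-(benzyloxy)-5-bromophenoxy]benzaldehyde | O=Cc1ccc(Oc2cc(Br)ccc2OCc2ccccc2)cc1 | intermediate
7 | 2-[3-({4-(benzyloxy)-3-(4-formylphenoxy)phenyl}ethynyl)phenoxy]-3-methoxybenzaldehyde | COc1cccc(C=O)c1Oc1cccc(c1)C#Cc1ccc(OCc2ccccc2)c(Oc2ccc(C=O)cc2)c1 | intermediate
8 | (Z)-2-[3-(2-{4-(benzyloxy)-3-(4-formylphenoxy)phenyl}ethenyl)phenoxy]-3-methoxybenzaldehyde | COc1cccc(C=O)c1Oc1cccc(c1)/C=C\c1ccc(OCc2ccccc2)c(Oc2ccc(C=O)cc2)c1 | intermediate (not isolated)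
9 | 2-[3-(2-{4-(benzyloxy)-3-(4-formylphenoxy)phenyl}ethyl)phenoxy]-3-methoxybenzaldehyde | COc1cccc(C=O)c1Oc1cccc(c1)CCc1ccc(OCc2ccccc2)c(Oc2ccc(C=O)cc2)c1 | intermediate
10 | macrocyclic stilbene benzyl ether (A–D bridge CH=CH, ring-C OBn; Z isomer drawn, E/Z mixture carried on) | COc1cccc(/C=C\c2ccc(Oc3cc(CCc4cccc5c4)ccc3OCc3ccccc3)cc2)c1O5 | intermediate
11 | CNP0309263.0 (achiral) | COc1cccc2c1Oc1cccc(c1)CCc1ccc(O)c(c1)Oc1ccc(cc1)CC2 | target

## Summary

Total step count: 6. Longest linear sequence: 5 steps (1 or 2 → 3 → 7 → 9 → 10 → 11, or 4 or 5 → 6 → 7 → 9 → 10 → 11).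

## Three steps most likely to fail, with fallbacks

**Step 5 (McMurry macrocyclisation).** The risk is oligomerisation or arrest at the pinacol stage. The fallback sets out from compound 9 and closes the ring by olefin metathesis instead of carbonyl coupling. Double Wittig methylenation of 9 (MePPh3Br, KOtBu, THF, 0 °C) gives the bis-styrene 2-[3-(2-{4-(benzyloxy)-3-(4-ethenylphenoxy)phenyl}ethyl)phenoxy]-1-ethenyl-3-methoxybenzene F1. Ring-closing metathesis of this diene (Grubbs II, toluene, 2 mM, 80 °C, ethene swept out) gives the macrocyclic stilbene, and the route is rejoined at compound 10.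

**Step 4 (saturating the alkyne without touching the aldehydes or the benzyl ether).** The risk is over-reduction of the formyl groups or incomplete reduction. The fallback sets out from compound 7 and postpones full saturation to the end. Lindlar semi-hydrogenation (H2, Pd/CaCO3–Pb, quinoline, EtOAc) stops at the Z-stilbene dialdehyde 8, which is isolated this time and whose Z geometry still allows ring closure. McMurry coupling of 8 under the step 5 conditions gives the macrocyclic diene benzyl ether (Z-CH=CH for the B–C bridge, CH=CH for the A–D bridge) F2. The final H2, Pd/C step then saturates both alkenes and removes the benzyl group, coming back to the route at compound 11.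

**Step 1 (SNAr on the hindered, methoxy-flanked fluoride with an alkyne-bearing phenoxide).** The risk is slow substitution, with phenoxide addition to the terminal alkyne competing if the reaction is forced. The fallback sets out from compounds 1 and 6 and moves this ether formation to after the alkyne is gone. Sonogashira coupling of free phenol 1 with bromide 6 (step 3 conditions) gives 4-{2-(benzyloxy)-5-[(3-hydroxyphenyl)ethynyl]phenoxy}benzaldehyde F3. Hydrogenation (H2, Pd/C, Ph2S, EtOAc) gives 4-{2-(benzyloxy)-5-[2-(3-hydroxyphenyl)ethyl]phenoxy}benzaldehyde F4. This alkyne-free phenol can be pushed in the SNAr with 2 (Cs2CO3, DMSO, 120 °C), which delivers the dialdehyde directly and rejoins the route at compound 9.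

## Further compounds

F1 | step 5 | 2-[3-(2-{4-(benzyloxy)-3-(4-ethenylphenoxy)phenyl}ethyl)phenoxy]-1-ethenyl-3-methoxybenzene | COc1cccc(C=C)c1Oc1cccc(c1)CCc1ccc(OCc2ccccc2)c(Oc2ccc(C=C)cc2)c1
F2 | step 4 | macrocyclic diene benzyl ether (B–C bridge Z-CH=CH, A–D bridge CH=CH drawn Z, ring-C OBn) | COc1cccc(/C=C\c2ccc(Oc3cc(/C=C\c4cccc5c4)ccc3OCc3ccccc3)cc2)c1O5
F3 | step 1 | 4-{2-(benzyloxy)-5-[(3-hydroxyphenyl)ethynyl]phenoxy}benzaldehyde | O=Cc1ccc(Oc2cc(C#Cc3cccc(O)c3)ccc2OCc2ccccc2)cc1
F4 | step 1 | 4-{2-(benzyloxy)-5-[2-(3-hydroxyphenyl)ethyl]phenoxy}benzaldehyde | O=Cc1ccc(Oc2cc(CCc3cccc(O)c3)ccc2OCc2ccccc2)cc1
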